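**Retrosynthetic overview**

1. The strategy rests on the trans-vicinal pair on the cyclohexane (ring A): C1' (bearing CO2H) and C2' (bearing the CH2CH2 linker, next to the gem-dimethyl carbon C3'). These two carbons are read as the ring-fusion carbons of a trans-octalin whose second ring (ring B) holds the carboxyl carbon, both linker CH2 groups and chromene C2 with its methyl, joined through a cleavable C=C.
2. Target ⇒ chromene acetal 29 ⇒ ring-closing metathesis of a 2-vinylaryl tertiary allyl ether ⇒ SNAr of (R)-tertiary allylic alcohol 21 on 2,6-difluoro-4-methylbenzaldehyde. Chromene C2 comes from Sharpless epoxidation and reductive opening of (E)-allylic alcohol 18.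
3. 18 ⇒ methyl ketone 15 ⇒ ozonolytic unzipping of ring B of octalin 12 ⇒ decarbonylation of the Diels–Alder adduct 11.
4. 11 ⇒ iminium-catalysed intramolecular Diels–Alder reaction of trienal 10, which forms C1'–C2' and the linker CH2–CH2 bond. 10 is built from isobutyronitrile, 5-bromopent-1-ene, Ph3P=CHCHO, vinyl-Bpin and 2-bromopropene.
5. Ring order: rings A and B together (step 6), ring B opened (step 8), pyran ring C closed onto the preformed benzene ring D (step 17).

Key step: step 6

Remark on the chemistry: 2,6-difluoro-4-methylbenzaldehyde 22 and (2S,5S)-5-benzyl-2-tert-butyl-3-methylimidazolidin-4-one are taken as catalogue compounds.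

**Route**

Step 1
Reactants: 1 isobutyronitrile; 2 5-bromopent-1-ene
Product: 3 2,2-dimethylhept-6-enenitrile
Conditions: LDA, THF, −78 °C; then 2, −78 °C → rt
Reagents that add atoms: none
Why: SN2 alkylation of the lithiated nitrile with a primary bromide installs the quaternary carbon cleanly, and no stereocentre is formed.

Step 2
Reactants: 3 2,2-dimethylhept-6-enenitrile
Product: 4 2,2-dimethylhept-6-enal
Conditions: DIBAL-H, toluene, −78 → 0 °C; 1 M HCl, 0 °C
Reagents that add atoms: water, O
Why: Partial reduction of the hindered nitrile stops at the aluminium aldimine, which is hydrolysed to the aldehyde on work-up, and the terminal alkene is inert.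

Step 3
Reactants: 4 2,2-dimethylhept-6-enal; 5 (triphenylphosphoranylidene)acetaldehyde
Product: 6 (2E)-4,4-dimethylnona-2,8-dienal
Conditions: toluene, 90 °C
Reagents that add atoms: none
Why: Wittig olefination with the stabilised formyl ylide should give the (E)-enal, and it is run before the diene exists so that the heating cannot start a thermal cycloaddition.

Step 4
Reactants: 6 (2E)-4,4-dimethylnona-2,8-dienal; 7 4,4,5,5-tetramethyl-2-vinyl-1,3,2-dioxaborolane
Product: 8 (2E,8E)-4,4-dimethyl-9-(4,4,5,5-tetramethyl-1,3,2-dioxaborolan-2-yl)nona-2,8-dienal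
Conditions: second-generation Grubbs catalyst RuCl2(=CHPh)(H2IMes)(PCy3) (5 mol %), 7 (3 equiv), CH2Cl2, 40 °C
Reagents that add atoms: none
Why: Olefin cross-metathesis of the terminal alkene with the vinylboronate should give the (E)-alkenylboronate, while the enal C=C, electron-poor and flanked by the quaternary carbon, stays out of the metathesis.

Step 5
Reactants: 8 (2E,8E)-4,4-dimethyl-9-(4,4,5,5-tetramethyl-1,3,2-dioxaborolan-2-yl)nona-2,8-dienal; 9 2-bromopropene
Product: 10 (2E,8E)-4,4,10-trimethylundeca-2,8,10-trienal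
Conditions: PdCl2(dppf)·CH2Cl2 (5 mol %), K3PO4 (3 M aq.), THF, 25–35 °C; product used at once
Reagents that add atoms: none
Why: Suzuki–Miyaura coupling proceeds with retention of alkene geometry and builds the (E)-2-methyl-1,3-diene near room temperature, so the trienal is never heated.

Step 6
Reactants: 10 (2E,8E)-4,4,10-trimethylundeca-2,8,10-trienal
Product: 11 (1S,4aR,8aS)-3,8,8-trimethyl-1,2,4a,5,6,7,8,8a-octahydronaphthalene-1-carbaldehyde
Conditions: (2S,5S)-5-benzyl-2-tert-butyl-3-methylimidazolidin-4-one (20 mol %), TfOH (20 mol %), MeCN/H2O 98:2, −10 → 5 °C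
Reagents that add atoms: none
Why: The enal of 10 condenses with the imidazolidinone salt to an (E)-configured, s-trans unsaturated iminium ion whose lowered LUMO lets the tethered 2-methyldiene add in a concerted, asynchronous [4+2] cycloaddition, after which hydrolysis releases 11 and the amine; the closest known reaction type is the secondary-amine (iminium) catalysed enantioselective intramolecular Diels–Alder reaction of (2E,7E,9E)-trienals. Ring B is the six-membered cycloaddition ring made of the four diene carbons and the two enal carbons (new bonds C2–C11 and C3–C8, trienal numbering), and ring A is the six-membered carbocycle that closes through the same C3–C8 bond over the four-carbon tether C4–C7, which sits exo to the diene in a chair-like arrangement. The absolute configuration at C8a is set by the catalyst: the benzyl group at C5 of the (2S,5S)-imidazolidinone covers one face of the iminium π system, the enal C=C lies on the side away from the tert-butyl group, and the diene adds to the open face of the β-carbon, the same facial rule that holds for intermolecular cycloadditions with this catalyst family. C4a follows from the endo transition state (iminium carbon under the diene), which with a four-atom tether gives the trans ring fusion, and C1 follows from the (E)-enal geometry but is erased in step 7. The step needs endo over exo selectivity, which secondary overlap with the iminium and the chair-like tether should provide, and it needs the catalysed path to outrun the uncatalysed racemic one, which is secured by running cold on a trienal that was made without heating; the gem-dimethyl group gives a Thorpe–Ingold assist to closure but also hinders C3, and this is where the risk of the route sits. Any (Z)-diene isomer carried from step 4 cannot reach the s-cis conformation and should be left unchanged.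

Step 7
Reactants: 11 (1S,4aR,8aS)-3,8,8-trimethyl-1,2,4a,5,6,7,8,8a-octahydronaphthalene-1-carbaldehyde
Product: 12 (4aR,8aR)-1,1,6-trimethyl-1,2,3,4,4a,7,8,8a-octahydronaphthalene
Conditions: RhCl(PPh3)3 (1.1 equiv), toluene, 110 °C
Reagents that add atoms: none
Why: Tsuji–Wilkinson decarbonylation (oxidative addition of the formyl C–H bond to monovalent rhodium, CO extrusion, C–H reductive elimination) removes the activating formyl carbon, so C1 becomes CH2 and the two ring-fusion centres are untouched.

Step 8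
Reactants: 12 (4aR,8aR)-1,1,6-trimethyl-1,2,3,4,4a,7,8,8a-octahydronaphthalene
Product: 15 4-[(1R,6S)-6-(dimethoxymethyl)-2,2-dimethylcyclohexyl]butan-2-one, via hydroperoxy ketal aldehyde 13 (not isolated), via hydroperoxy ketal acetal 14 (not isolated)
Conditions: O3, CH2Cl2/MeOH 5:1, −78 °C; TsOH·H2O (cat.), −78 °C → rt; NaHCO3 (to quench the acid), Me2S, rt
Reagents that add atoms: ozone, [O-][O+]=O; methanol, CO
Why: Terminus-differentiating ozonolysis in methanol: the carbonyl oxide forms at the more substituted alkene carbon and is trapped as the methoxy hydroperoxide, the aldehyde terminus is acetalised under acid and Me2S then reduces the hydroperoxide to the methyl ketone, while the trans-diequatorial ring centres are the stable arrangement and are not at risk.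

Step 9
Reactants: 15 4-[(1R,6S)-6-(dimethoxymethyl)-2,2-dimethylcyclohexyl]butan-2-one; 16 triethyl phosphonoacetate
Product: 17 ethyl (2E)-5-[(1R,6S)-6-(dimethoxymethyl)-2,2-dimethylcyclohexyl]-3-methylpent-2-enoate
Conditions: NaH, THF, 0 → 60 °C; chromatographic removal of the (Z)-isomer
Reagents that add atoms: none
Why: Horner–Wadsworth–Emmons olefination of the methyl ketone should favour the (E)-trisubstituted enoate (larger chain trans to the ester), the acetal is inert to base, and the minor geometric isomer is separated.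

Step 10
Reactants: 17 ethyl (2E)-5-[(1R,6S)-6-(dimethoxymethyl)-2,2-dimethylcyclohexyl]-3-methylpent-2-enoate
Product: 18 (2E)-5-[(1R,6S)-6-(dimethoxymethyl)-2,2-dimethylcyclohexyl]-3-methylpent-2-en-1-ol
Conditions: DIBAL-H (2.5 equiv), CH2Cl2, −78 °C; Rochelle salt work-up
Reagents that add atoms: none
Why: DIBAL-H reduces the conjugated ester by 1,2-addition to the allylic alcohol, and the ring carbon C1' is carried as an acetal so that no second reducible carbonyl is present.

Step 11
Reactants: 18 (2E)-5-[(1R,6S)-6-(dimethoxymethyl)-2,2-dimethylcyclohexyl]-3-methylpent-2-en-1-ol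
Product: 19 [(2R,3R)-3-{2-[(1R,6S)-6-(dimethoxymethyl)-2,2-dimethylcyclohexyl]ethyl}-3-methyloxiran-2-yl]methanol
Conditions: Ti(OiPr)4 (10 mol %), D-(−)-diethyl tartrate (12 mol %), t-BuOOH (anhydrous, 2 equiv), 4 Å molecular sieves, CH2Cl2, −20 °C
Reagents that add atoms: tert-butyl hydroperoxide, CC(C)(C)OO
Why: Sharpless asymmetric epoxidation under reagent control: with the D-(−)-tartrate the (E)-trisubstituted allylic alcohol should give the (2R,3R)-epoxide (the mirror image of the (2S,3S)-epoxide that geraniol gives with the L-(+)-tartrate), which fixes the future chromene C2 irrespective of the remote ring centres.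

Step 12
Reactants: 19 [(2R,3R)-3-{2-[(1R,6S)-6-(dimethoxymethyl)-2,2-dimethylcyclohexyl]ethyl}-3-methyloxiran-2-yl]methanol
Product: 20 (2S,3R)-3-{2-[(1R,6S)-6-(dimethoxymethyl)-2,2-dimethylcyclohexyl]ethyl}-2-(iodomethyl)-3-methyloxirane
Conditions: I2, PPh3, imidazole, CH2Cl2, 0 °C
Reagents that add atoms: iodine, II
Why: Appel-type iodination replaces the primary hydroxyl by SN2 at CH2 without touching either epoxide carbon (the C2 descriptor changes only because iodine raises the CIP rank of CH2I).

Step 13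
Reactants: 20 (2S,3R)-3-{2-[(1R,6S)-6-(dimethoxymethyl)-2,2-dimethylcyclohexyl]ethyl}-2-(iodomethyl)-3-methyloxirane
Product: 21 (3R)-5-[(1R,6S)-6-(dimethoxymethyl)-2,2-dimethylcyclohexyl]-3-methylpent-1-en-3-ol
Conditions: Zn dust, AcOH (2 equiv), MeOH, 0 °C → rt
Reagents that add atoms: none
Why: Zinc inserts into the C–I bond and the β-alkoxy organozinc eliminates with opening of the epoxide (reductive β-elimination of a 2,3-epoxy iodide), giving the tertiary allylic alcohol with the C3–O bond, and hence the (R) configuration, retained.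

Step 14
Reactants: 21 (3R)-5-[(1R,6S)-6-(dimethoxymethyl)-2,2-dimethylcyclohexyl]-3-methylpent-1-en-3-ol; 22 2,6-difluoro-4-methylbenzaldehyde
Product: 23 2-({(3R)-5-[(1R,6S)-6-(dimethoxymethyl)-2,2-dimethylcyclohexyl]-3-methylpent-1-en-3-yl}oxy)-6-fluoro-4-methylbenzaldehyde
Conditions: KH, 18-crown-6 (cat.), THF, 0 °C; then 22 (1.2 equiv), 0 °C → rt
Reagents that add atoms: none
Why: Nucleophilic aromatic substitution (SNAr): the potassium tertiary alkoxide displaces one fluoride ortho to the formyl group of the doubly activated arene, the carbinol C–O bond is not broken so (R) is kept, and the product ether is deactivated toward a second substitution.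

Step 15
Reactants: 23 2-({(3R)-5-[(1R,6S)-6-(dimethoxymethyl)-2,2-dimethylcyclohexyl]-3-methylpent-1-en-3-yl}oxy)-6-fluoro-4-methylbenzaldehyde
Product: 26 2-[(tert-butyldimethylsilyl)oxy]-6-({(3R)-5-[(1R,6S)-6-(dimethoxymethyl)-2,2-dimethylcyclohexyl]-3-methylpent-1-en-3-yl}oxy)-4-methylbenzaldehyde, via sulfonylethyl aryl ether 24 (not isolated), via sodium phenoxide 25 (not isolated)
Conditions: MeSO2CH2CH2OH (1.2 equiv), NaH (2.5 equiv), DMF, 0 °C → rt; then TBSCl (2 equiv), 0 °C → rt
Reagents that add atoms: 2-(methylsulfonyl)ethanol, CS(=O)(=O)CCO; tert-butyldimethylsilyl chloride, CC(C)(C)[Si](C)(C)Cl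
Why: A second SNAr with the alkoxide of 2-(methylsulfonyl)ethanol as hydroxide surrogate, E1cB loss of methyl vinyl sulfone to the phenoxide and O-silylation in the same flask install the protected C5 oxygen while the formyl group still activates the ring.

Step 16
Reactants: 26 2-[(tert-butyldimethylsilyl)oxy]-6-({(3R)-5-[(1R,6S)-6-(dimethoxymethyl)-2,2-dimethylcyclohexyl]-3-methylpent-1-en-3-yl}oxy)-4-methylbenzaldehyde; 27 methyltriphenylphosphonium bromide
Product: 28 tert-butyl[3-({(3R)-5-[(1R,6S)-6-(dimethoxymethyl)-2,2-dimethylcyclohexyl]-3-methylpent-1-en-3-yl}oxy)-2-ethenyl-5-methylphenoxy]dimethylsilane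
Conditions: 27, NaHMDS, THF, 0 °C; then 26, 0 °C → rt
Reagents that add atoms: none
Why: Wittig methylenation with the salt-free ylide converts the hindered aryl aldehyde into the styrene under non-nucleophilic conditions that spare the aryl silyl ether and the acetal.

Step 17
Reactants: 28 tert-butyl[3-({(3R)-5-[(1R,6S)-6-(dimethoxymethyl)-2,2-dimethylcyclohexyl]-3-methylpent-1-en-3-yl}oxy)-2-ethenyl-5-methylphenoxy]dimethylsilane
Product: 29 tert-butyl{[(2R)-2-{2-[(1R,6S)-6-(dimethoxymethyl)-2,2-dimethylcyclohexyl]ethyl}-2,7-dimethyl-2H-chromen-5-yl]oxy}dimethylsilane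
Conditions: second-generation Grubbs catalyst RuCl2(=CHPh)(H2IMes)(PCy3) (5–10 mol %), CH2Cl2, 40 °C, exclusion of light
Reagents that add atoms: none
Why: Ring-closing metathesis of the styrene with the vinyl group on the quaternary carbon closes the pyran ring C as a cis-disubstituted C3=C4 alkene without breaking the C2–O bond, so the (R) centre is carried over, and the low temperature avoids aryl-ether Claisen rearrangement and electrocyclic ring opening of the chromene.

Step 18
Reactants: 29 tert-butyl{[(2R)-2-{2-[(1R,6S)-6-(dimethoxymethyl)-2,2-dimethylcyclohexyl]ethyl}-2,7-dimethyl-2H-chromen-5-yl]oxy}dimethylsilane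
Product: 30 (1S,2R)-2-{2-[(2R)-5-[(tert-butyldimethylsilyl)oxy]-2,7-dimethyl-2H-chromen-2-yl]ethyl}-3,3-dimethylcyclohexane-1-carbaldehyde
Conditions: PPTS (cat.), acetone/H2O 10:1, 45 °C
Reagents that add atoms: water, O
Why: Mild acid-catalysed acetal hydrolysis frees the aldehyde while the aryl silyl ether and the chromene tolerate pyridinium tosylate, and the aldehyde α-centre already holds the more stable trans-diequatorial arrangement.

Step 19
Reactants: 30 (1S,2R)-2-{2-[(2R)-5-[(tert-butyldimethylsilyl)oxy]-2,7-dimethyl-2H-chromen-2-yl]ethyl}-3,3-dimethylcyclohexane-1-carbaldehyde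
Product: 31 (1S,2R)-2-{2-[(2R)-5-[(tert-butyldimethylsilyl)oxy]-2,7-dimethyl-2H-chromen-2-yl]ethyl}-3,3-dimethylcyclohexane-1-carboxylic acid
Conditions: NaClO2, NaH2PO4, 2-methyl-2-butene (large excess), t-BuOH/THF/H2O, 0 °C → rt
Reagents that add atoms: sodium chlorite, [Na+].[O-]Cl=O
Why: Pinnick oxidation converts the aldehyde into the acid without epimerisation, the alkene scavenger removes hypochlorous acid, and the phenol is kept silylated so that the electron-rich ring is not chlorinated.

Step 20
Reactants: 31 (1S,2R)-2-{2-[(2R)-5-[(tert-butyldimethylsilyl)oxy]-2,7-dimethyl-2H-chromen-2-yl]ethyl}-3,3-dimethylcyclohexane-1-carboxylic acid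
Product: 32 (1S,2R)-2-{2-[(2R)-5-hydroxy-2,7-dimethyl-2H-chromen-2-yl]ethyl}-3,3-dimethylcyclohexane-1-carboxylic acid (CNP0144010.1)
Conditions: TBAF, AcOH, THF, 0 °C; pH 4 buffer work-up
Reagents that add atoms: none
Why: Fluoride-mediated cleavage of the aryl silyl ether is fast under buffered, near-neutral conditions that leave the acid-, heat- and light-sensitive 2H-chromene and all three stereocentres untouched.

**Compound list**

1 | isobutyronitrile | CC(C)C#N | starting material
2 | 5-bromopent-1-ene | C=CCCCBr | starting material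
3 | 2,2-dimethylhept-6-enenitrile | N#CC(C)(C)CCCC=C | intermediate
4 | 2,2-dimethylhept-6-enal | O=CC(C)(C)CCCC=C | intermediate
5 | (triphenylphosphoranylidene)acetaldehyde | O=CC=P(c1ccccc1)(c1ccccc1)c1ccccc1 | starting material
6 | (2E)-4,4-dimethylnona-2,8-dienal | O=C/C=C/C(C)(C)CCCC=C | intermediate
7 | 4,4,5,5-tetramethyl-2-vinyl-1,3,2-dioxaborolane | C=CB1OC(C)(C)C(C)(C)O1 | starting material
8 | (2E,8E)-4,4-dimethyl-9-(4,4,5,5-tetramethyl-1,3,2-dioxaborolan-2-yl)nona-2,8-dienal | O=C/C=C/C(C)(C)CCC/C=C/B1OC(C)(C)C(C)(C)O1 | intermediate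
9 | 2-bromopropene | CC(Br)=C | starting material
10 | (2E,8E)-4,4,10-trimethylundeca-2,8,10-trienal | O=C/C=C/C(C)(C)CCC/C=C/C(C)=C | intermediate
11 | (1S,4aR,8aS)-3,8,8-trimethyl-1,2,4a,5,6,7,8,8a-octahydronaphthalene-1-carbaldehyde | O=C[C@H]1CC(C)=C[C@H]2CCCC(C)(C)[C@H]12 | intermediate
12 | (4aR,8aR)-1,1,6-trimethyl-1,2,3,4,4a,7,8,8a-octahydronaphthalene | CC1=C[C@H]2CCCC(C)(C)[C@@H]2CC1 | intermediate
13 | (1S,2R)-2-(3-hydroperoxy-3-methoxybutyl)-3,3-dimethylcyclohexane-1-carbaldehyde (mixture at the ketal carbon) | CC(OC)(OO)CC[C@@H]1[C@@H](C=O)CCCC1(C)C | intermediate (not isolated)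
14 | 4-[(1R,6S)-6-(dimethoxymethyl)-2,2-dimethylcyclohexyl]-2-methoxybutan-2-yl hydroperoxide (mixture at the ketal carbon) | CC(OC)(OO)CC[C@@H]1[C@@H](C(OC)OC)CCCC1(C)C | intermediate (not isolated)
15 | 4-[(1R,6S)-6-(dimethoxymethyl)-2,2-dimethylcyclohexyl]butan-2-one | CC(=O)CC[C@@H]1[C@@H](C(OC)OC)CCCC1(C)C | intermediate
16 | triethyl phosphonoacetate | CCOC(=O)CP(=O)(OCC)OCC | starting material
17 | ethyl (2E)-5-[(1R,6S)-6-(dimethoxymethyl)-2,2-dimethylcyclohexyl]-3-methylpent-2-enoate | CCOC(=O)/C=C(\C)CC[C@@H]1[C@@H](C(OC)OC)CCCC1(C)C | intermediate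
18 | (2E)-5-[(1R,6S)-6-(dimethoxymethyl)-2,2-dimethylcyclohexyl]-3-methylpent-2-en-1-ol | OC/C=C(\C)CC[C@@H]1[C@@H](C(OC)OC)CCCC1(C)C | intermediate
19 | [(2R,3R)-3-{2-[(1R,6S)-6-(dimethoxymethyl)-2,2-dimethylcyclohexyl]ethyl}-3-methyloxiran-2-yl]methanol | OC[C@H]1O[C@]1(C)CC[C@@H]2[C@@H](C(OC)OC)CCCC2(C)C | intermediate
20 | (2S,3R)-3-{2-[(1R,6S)-6-(dimethoxymethyl)-2,2-dimethylcyclohexyl]ethyl}-2-(iodomethyl)-3-methyloxirane | IC[C@H]1O[C@]1(C)CC[C@@H]2[C@@H](C(OC)OC)CCCC2(C)C | intermediate
21 | (3R)-5-[(1R,6S)-6-(dimethoxymethyl)-2,2-dimethylcyclohexyl]-3-methylpent-1-en-3-ol | C=C[C@](C)(O)CC[C@@H]1[C@@H](C(OC)OC)CCCC1(C)C | intermediate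
22 | 2,6-difluoro-4-methylbenzaldehyde | Cc1cc(F)c(C=O)c(F)c1 | starting material
23 | 2-({(3R)-5-[(1R,6S)-6-(dimethoxymethyl)-2,2-dimethylcyclohexyl]-3-methylpent-1-en-3-yl}oxy)-6-fluoro-4-methylbenzaldehyde | C=C[C@](C)(Oc1cc(C)cc(F)c1C=O)CC[C@@H]1[C@@H](C(OC)OC)CCCC1(C)C | intermediate
24 | 2-({(3R)-5-[(1R,6S)-6-(dimethoxymethyl)-2,2-dimethylcyclohexyl]-3-methylpent-1-en-3-yl}oxy)-4-methyl-6-[2-(methylsulfonyl)ethoxy]benzaldehyde | C=C[C@](C)(Oc1cc(C)cc(OCCS(C)(=O)=O)c1C=O)CC[C@@H]1[C@@H](C(OC)OC)CCCC1(C)C | intermediate (not isolated)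
25 | sodium 3-({(3R)-5-[(1R,6S)-6-(dimethoxymethyl)-2,2-dimethylcyclohexyl]-3-methylpent-1-en-3-yl}oxy)-2-formyl-5-methylphenolate | C=C[C@](C)(Oc1cc(C)cc([O-])c1C=O)CC[C@@H]1[C@@H](C(OC)OC)CCCC1(C)C.[Na+] | intermediate (not isolated)
26 | 2-[(tert-butyldimethylsilyl)oxy]-6-({(3R)-5-[(1R,6S)-6-(dimethoxymethyl)-2,2-dimethylcyclohexyl]-3-methylpent-1-en-3-yl}oxy)-4-methylbenzaldehyde | C=C[C@](C)(Oc1cc(C)cc(O[Si](C)(C)C(C)(C)C)c1C=O)CC[C@@H]1[C@@H](C(OC)OC)CCCC1(C)C | intermediate
27 | methyltriphenylphosphonium bromide | C[P+](c1ccccc1)(c1ccccc1)c1ccccc1.[Br-] | starting material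
28 | tert-butyl[3-({(3R)-5-[(1R,6S)-6-(dimethoxymethyl)-2,2-dimethylcyclohexyl]-3-methylpent-1-en-3-yl}oxy)-2-ethenyl-5-methylphenoxy]dimethylsilane | C=C[C@](C)(Oc1cc(C)cc(O[Si](C)(C)C(C)(C)C)c1C=C)CC[C@@H]1[C@@H](C(OC)OC)CCCC1(C)C | intermediate
29 | tert-butyl{[(2R)-2-{2-[(1R,6S)-6-(dimethoxymethyl)-2,2-dimethylcyclohexyl]ethyl}-2,7-dimethyl-2H-chromen-5-yl]oxy}dimethylsilane | Cc1cc(O[Si](C)(C)C(C)(C)C)c2c(c1)O[C@](C)(CC[C@@H]1[C@@H](C(OC)OC)CCCC1(C)C)C=C2 | intermediate
30 | (1S,2R)-2-{2-[(2R)-5-[(tert-butyldimethylsilyl)oxy]-2,7-dimethyl-2H-chromen-2-yl]ethyl}-3,3-dimethylcyclohexane-1-carbaldehyde | Cc1cc(O[Si](C)(C)C(C)(C)C)c2c(c1)O[C@](C)(CC[C@@H]1[C@@H](C=O)CCCC1(C)C)C=C2 | intermediate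
31 | (1S,2R)-2-{2-[(2R)-5-[(tert-butyldimethylsilyl)oxy]-2,7-dimethyl-2H-chromen-2-yl]ethyl}-3,3-dimethylcyclohexane-1-carboxylic acid | Cc1cc(O[Si](C)(C)C(C)(C)C)c2c(c1)O[C@](C)(CC[C@@H]1[C@@H](C(=O)O)CCCC1(C)C)C=C2 | intermediate
32 | (1S,2R)-2-{2-[(2R)-5-hydroxy-2,7-dimethyl-2H-chromen-2-yl]ethyl}-3,3-dimethylcyclohexane-1-carboxylic acid | Cc1cc(O)c2c(c1)O[C@](C)(CC[C@@H]1[C@@H](C(=O)O)CCCC1(C)C)C=C2 | target

**Step count and risks**

Total step count: 20. Longest linear sequence: 20 steps (1 → 32).

Steps most likely to fail: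

1. Step 6 (key cycloaddition). The β-carbon of the iminium carries the quaternary CMe2 carbon, so C3–C8 bond formation may be slow. The developing peri contact between the equatorial methyl and the iminium-bearing carbon may let the exo (cis-fused) pathway or the uncatalysed racemic pathway compete, with loss of turnover, of diastereocontrol or of enantiocontrol. Fallback: an auxiliary-controlled, Lewis-acid-promoted cycloaddition that sets out from trienal 10 and returns at aldehyde 11.
   - Pinnick oxidation (NaClO2, NaH2PO4, 2-methyl-2-butene) should give (2E,8E)-4,4,10-trimethylundeca-2,8,10-trienoic acid F1.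
   - Pivaloyl chloride/Et3N (THF, −20 °C) gives the mixed anhydride 2,2-dimethylpropanoic (2E,8E)-4,4,10-trimethylundeca-2,8,10-trienoic anhydride F2, which is not isolated. It acylates lithiated (4S)-4-benzyl-1,3-oxazolidin-2-one to give (4S)-4-benzyl-3-[(2E,8E)-4,4,10-trimethylundeca-2,8,10-trienoyl]-1,3-oxazolidin-2-one F3.
   - Me2AlCl (CH2Cl2, −30 °C) forms the chelated s-cis acyl imide, and the diene should add through the endo transition state to the face opposite the benzyl group. This should give (4S)-4-benzyl-3-{[(1S,4aR,8aS)-3,8,8-trimethyl-1,2,4a,5,6,7,8,8a-octahydronaphthalen-1-yl]carbonyl}-1,3-oxazolidin-2-one F4.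
   - LiBH4 (THF, 1 equiv MeOH, 0 °C) cleaves the auxiliary to [(1S,4aR,8aS)-3,8,8-trimethyl-1,2,4a,5,6,7,8,8a-octahydronaphthalen-1-yl]methanol F5, and Dess–Martin periodinane oxidation gives 11.

2. Step 14 (aryl ether formation). Substitution by the hindered tertiary alkoxide may be slow, while reversible addition of the alkoxide to the formyl group and hydride-transfer (Cannizzaro/Tishchenko-type) consumption of the aldehyde compete. Fallback: the substitution is done on a carbonyl-free, more strongly activated nitrile, and the aldehyde is unveiled afterwards. It sets out from 22 and 21 and returns at 23.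
   - 22 is condensed with NH2OH·HCl/NaOAc to (E)-N-[(2,6-difluoro-4-methylphenyl)methylidene]hydroxylamine F6, which is dehydrated (Ac2O, heat) to 2,6-difluoro-4-methylbenzonitrile F7.
   - The potassium alkoxide of 21 (KH, THF, 0 °C → rt) displaces one fluoride of F7 to give 2-({(3R)-5-[(1R,6S)-6-(dimethoxymethyl)-2,2-dimethylcyclohexyl]-3-methylpent-1-en-3-yl}oxy)-6-fluoro-4-methylbenzonitrile F8.
   - DIBAL-H (toluene, −78 °C) with a buffered citric acid work-up reduces the nitrile to aldehyde 23.

3. Step 7 (decarbonylation). Oxidative addition at the hindered secondary aldehyde may be slow, and rhodium hydride intermediates may move the ring B double bond or undergo β-hydride elimination, which would shift the position at which ring B is cut in step 8. Fallback: radical decarboxylation, which sets out from 11 and returns at 12.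
   - Pinnick oxidation gives (1S,4aR,8aS)-3,8,8-trimethyl-1,2,4a,5,6,7,8,8a-octahydronaphthalene-1-carboxylic acid F9.
   - DCC/DMAP coupling with N-hydroxypyridine-2-thione in the dark gives the thiohydroxamate ester 2-thioxopyridin-1(2H)-yl (1S,4aR,8aS)-3,8,8-trimethyl-1,2,4a,5,6,7,8,8a-octahydronaphthalene-1-carboxylate F10.
   - Visible-light irradiation with t-BuSH (benzene, rt; Barton reductive decarboxylation) replaces the carboxyl group by hydrogen and gives 12, with thiol trapping expected to outpace homoallyl radical rearrangement.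

**Further compounds**

F1 | step 6 | (2E,8E)-4,4,10-trimethylundeca-2,8,10-trienoic acid | OC(=O)/C=C/C(C)(C)CCC/C=C/C(C)=C
F2 | step 6 | 2,2-dimethylpropanoic (2E,8E)-4,4,10-trimethylundeca-2,8,10-trienoic anhydride | CC(C)(C)C(=O)OC(=O)/C=C/C(C)(C)CCC/C=C/C(C)=C
F3 | step 6 | (4S)-4-benzyl-3-[(2E,8E)-4,4,10-trimethylundeca-2,8,10-trienoyl]-1,3-oxazolidin-2-one | O=C(/C=C/C(C)(C)CCC/C=C/C(C)=C)N1[C@@H](Cc2ccccc2)COC1=O
F4 | step 6 | (4S)-4-benzyl-3-{[(1S,4aR,8aS)-3,8,8-trimethyl-1,2,4a,5,6,7,8,8a-octahydronaphthalen-1-yl]carbonyl}-1,3-oxazolidin-2-one | O=C([C@H]1CC(C)=C[C@H]2CCCC(C)(C)[C@H]12)N3[C@@H](Cc4ccccc4)COC3=O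
F5 | step 6 | [(1S,4aR,8aS)-3,8,8-trimethyl-1,2,4a,5,6,7,8,8a-octahydronaphthalen-1-yl]methanol | OC[C@H]1CC(C)=C[C@H]2CCCC(C)(C)[C@H]12
F6 | step 14 | (E)-N-[(2,6-difluoro-4-methylphenyl)methylidene]hydroxylamine | Cc1cc(F)c(/C=N/O)c(F)c1
F7 | step 14 | 2,6-difluoro-4-methylbenzonitrile | Cc1cc(F)c(C#N)c(F)c1
F8 | step 14 | 2-({(3R)-5-[(1R,6S)-6-(dimethoxymethyl)-2,2-dimethylcyclohexyl]-3-methylpent-1-en-3-yl}oxy)-6-fluoro-4-methylbenzonitrile | C=C[C@](C)(Oc1cc(C)cc(F)c1C#N)CC[C@@H]1[C@@H](C(OC)OC)CCCC1(C)C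
F9 | step 7 | (1S,4aR,8aS)-3,8,8-trimethyl-1,2,4a,5,6,7,8,8a-octahydronaphthalene-1-carboxylic acid | OC(=O)[C@H]1CC(C)=C[C@H]2CCCC(C)(C)[C@H]12
F10 | step 7 | 2-thioxopyridin-1(2H)-yl (1S,4aR,8aS)-3,8,8-trimethyl-1,2,4a,5,6,7,8,8a-octahydronaphthalene-1-carboxylate | S=c1ccccn1OC(=O)[C@H]1CC(C)=C[C@H]2CCCC(C)(C)[C@H]12
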